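The numbers in the tables were generated by integration with constants of no real substance; the scatter is artificial.

The vessel was closed, stirred and isothermal, and three earlier runs stood behind it.

| flask | substrate | partner | remark | time |
|---|---|---|---|---|
| Monday's | 0.30 M | 0.40 M | run made earlier |  |
| Tuesday's | 0.30 M | 0.90 M | run made earlier |  |
| Wednesday's | 0.45 M | 0.60 M | run made earlier |  |
| flask | 0.30 M | 0.600 M |  | 20 h |

| run | time / h | substrate / % | target / % |
|---|---|---|---|
| Monday's | 5.00 | 0 | 41.5 |
| Monday's | 10.0 | 0 | 42.6 |
| Monday's | 15.0 | 1.0 | 41.0 |
| Monday's | 20.0 | 0.7 | 42.5 |
| Monday's | 25.0 | 0 | 42.6 |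
| Tuesday's | 5.00 | 0 | 47.9 |
| Tuesday's | 10.0 | 0.1 | 47.4 |
| Tuesday's | 15.0 | 0 | 48.3 |
| Tuesday's | 20.0 | 0.1 | 47.9 |
| Tuesday's | 25.0 | 0 | 47.9 |
| Wednesday's | 2.00 | 0.3 | 42.2 |
| Wednesday's | 6.00 | 0 | 42.2 |
| Wednesday's | 12.0 | 0 | 40.9 |
| Wednesday's | 15.0 | 0 | 41.9 |
| Wednesday's | 25.0 | 0.2 | 42.0 |

(each reading ± 0.5 percentage points)

- the reaction counts as stopped when no species that holds the substrate changes by six tenths of a point or more over the second half of the time

- why nothing more happens at 20 h, or that something still does (forward and back rates have come level / the partner has run out first / all of the substrate has reacted / it is still moving)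
- part of the substrate gone at 20 h
- the target standing at 20 h, as a percentage of the substrate charged

I counted turnovers. On Wednesday, at this flask's partner charge, the substrate read 0.3% at 2.00 h, and adding two scatters I took 1.30% as a high estimate of what stood there. For a first-order loss that gave an estimated half-life of 0.319 h, on the long side, so I put the starting rate at 2.17 h⁻¹ of the substrate present, on the low side. Two things slowed it. Loss of substrate cut it by a factor of 2 per half-life, and the partner, if it counted and went one for one, cut it by at most 2.00 over the run. After 7.64 half-lives the accumulated factor came to 200 and the reckoned substrate stood at the scatter. Even with the partner's factor, I reckoned that at 4.88 h, earlier than 10.0 h. My half-life count, the half-lives that fit into the asked time, came to 62.7, so I expected the flask to stop with its substrate reacted. The count says nothing of yield. The flask's partner-to-substrate ratio of 2.00 lay between Monday's 1.33 and Tuesday's 3.00, so I placed the target between their readings at 20.0 h, 42.5% and 47.9%.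

The forecast gave all of the substrate has reacted, 100% gone and 45% target: “So the reaction stops because the substrate is used up, not through equilibrium.”

The flask gave all of the substrate has reacted, with 100% gone and 45.3% target. It reached half of its conversion at 0.177 h. Taken as a half-life, that fits 113 times into the asked time, more than my count of 62.7, and the substrate stood at 0.0708% by 2.00 h, under the scatter. For this flask the hours past 20 h bought no target: it stood at 45.3% at 200 h.

    target ⇌ isomer of the product (K = 0.880, k = 0.110 min⁻¹)
    substrate → intermediate (k = 0.0590 min⁻¹)
    substrate + intermediate → side product (k = 2.00 L mol⁻¹ min⁻¹)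
    partner + intermediate → target (k = 6.40 L mol⁻¹ min⁻¹)

For the neighbour charged with 0.36 M of partner, near Monday's 0.40 M, the partner's factor on the same one-for-one assumption rose to 6.00, so my count of 62.7 fell to 10.5, still above the 7.64 half-lives needed, and I expected its substrate to be gone. It held 0% substrate, the limiting reagent, against 36% of its partner, with 40.6% target.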